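## Retrosynthetic overview

1. Fischerin ⇒ (global fluoride deprotection, C–OH oxidation) ⇒ C3–C(acyl) bond: a 3-lithio-N-alkoxy-2-pyridone bearing the finished epoxydiol ring + a cis-decalin aldehyde.
2. Epoxydiol ring ⇒ hydroxyl-directed, catalyst-controlled desymmetrising epoxidation (C–O formation, key step) of a meso trans-cyclohexa-2,5-diene-1,4-diol, then diimide saturation of the second alkene.
3. Dienediol ⇒ Luche reduction of a p-quinol ⇒ 5-lithiopyridone + benzoquinone mono-dimethyl ketal.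
4. N-Hydroxypyridone core ⇒ 5-bromo-2,4-dichloropyridine by N-oxidation, double SNAr hydrolysis and SEM protection.
5. cis-Decalin (rings A and B closed together) ⇒ endo intramolecular Diels–Alder (IMDA) of a (2Z,8E,10E)-trienal, then C1 epimerisation; the triene comes from sorbyl acetate, a C4 Grignard reagent and a Still–Gennari olefination. Ring order: pyridone (bought) → cyclohexadiene attached → epoxide; decalin made separately; fragments joined last.

Assumption: the facial sense of the two chiral catalysts (steps 6 and 12) is taken by analogy with their closest known uses; if a first run shows the opposite sense, the mirror-image catalyst is used and nothing else changes.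

Abbreviations: SEM = CH2OCH2CH2SiMe3 (SEMO = OCH2OCH2CH2SiMe3); TES = SiEt3. Decalin numbering: C1 bears the carbonyl carbon, C2 the methyl, C3=C4 the alkene, C4a/C8a the ring fusion.

## Route

Step 1
Reactants: 1 4-chloro-1,1-dimethoxybutane; 2 (2E,4E)-hexa-2,4-dien-1-yl acetate (sorbyl acetate)
Product: 4 (6E,8E)-1,1-dimethoxydeca-6,8-diene, via Grignard reagent 3 (not isolated)
Conditions: Mg, THF, reflux; then 2, Li2CuCl4 (3 mol%), THF, −20 to 0 °C
Reagents that add atoms: none
Why: Copper-catalysed Grignard/allylic acetate cross-coupling substitutes the primary acetate at its α-carbon and keeps the E,E-diene geometry of the sorbyl unit.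

Step 2
Reactants: 4 (6E,8E)-1,1-dimethoxydeca-6,8-diene
Product: 5 (6E,8E)-deca-6,8-dienal
Conditions: 1 M HCl (cat.), THF/H2O, 23 °C
Reagents that add atoms: water, O
Why: Simple acetal hydrolysis; the unactivated conjugated diene is inert to dilute acid at room temperature.

Step 3
Reactants: 5 (6E,8E)-deca-6,8-dienal; 6 methyl 2-[bis(2,2,2-trifluoroethoxy)phosphoryl]acetate
Product: 7 methyl (2Z,8E,10E)-dodeca-2,8,10-trienoate
Conditions: KN(SiMe3)2, 18-crown-6, THF, −78 °C
Reagents that add atoms: none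
Why: Still–Gennari olefination, in which fast irreversible elimination from the electron-poor phosphonate adduct gives the Z-enoate (typically >15:1).

Step 4
Reactants: 7 methyl (2Z,8E,10E)-dodeca-2,8,10-trienoate
Product: 8 (2Z,8E,10E)-dodeca-2,8,10-trien-1-ol
Conditions: iBu2AlH (2.2 equiv), CH2Cl2, −78 °C
Reagents that add atoms: none
Why: 1,2-Reduction of the enoate by the aluminium hydride leaves all three alkene geometries untouched.

Step 5
Reactants: 8 (2Z,8E,10E)-dodeca-2,8,10-trien-1-ol
Product: 9 (2Z,8E,10E)-dodeca-2,8,10-trienal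
Conditions: Dess–Martin periodinane, pyridine, CH2Cl2, 0 °C; used at once
Reagents that add atoms: none
Why: Buffered Dess–Martin oxidation is neutral and fast, so the isomerisation-prone Z-enal is formed without Z→E leakage.

Step 6
Reactants: 9 (2Z,8E,10E)-dodeca-2,8,10-trienal
Product: 11 (1R,2S,4aR,8aR)-2-methyl-1,2,4a,5,6,7,8,8a-octahydronaphthalene-1-carbaldehyde, via all-cis aldehyde 10 (not isolated)
Conditions: (S)-1-(2-methylphenyl)-3,3-diphenyltetrahydro-1H,3H-pyrrolo[1,2-c][1,3,2]oxazaborole·HN(SO2CF3)2 (20 mol%), CH2Cl2, −78 to −40 °C; then Et3N, DBU (0.2 equiv), 23 °C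
Reagents that add atoms: none
Why: Proposed new method: enantioselective endo IMDA of a Z-enal under a chiral N-protonated oxazaborolidine; the boron-bound s-trans Z-enal is held by B–O coordination and a formyl C–H···O contact, the tethered E,E-diene can reach it only in the endo mode with the four-carbon tether cis to the formyl group, so C1, C2, C4a and C8a form all-cis (cis ring fusion, Me cis to C5) with the catalyst choosing the 4aR,8aR enantioface, and DBU then inverts only the enolisable C1 to the equatorial CHO that is trans to both neighbours (the all-cis epimer suffers a syn-diaxial CHO/C5 or Me/C8 clash in either half-chair); closest known reactions are the oxazaborolidinium-catalysed IMDA of (E)-trienals and the Me2AlCl-promoted endo IMDA of racemic (Z)-2,8,10-trienals.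

Step 7
Reactants: 12 5-bromo-2,4-dichloropyridine
Product: 13 5-bromo-2,4-dichloropyridine 1-oxide
Conditions: urea·H2O2, (CF3CO)2O, CH2Cl2, 0 to 23 °C
Reagents that add atoms: hydrogen peroxide (as its urea adduct), OO
Why: Trifluoroperacetic acid made in the flask is electrophilic enough to N-oxidise this electron-poor pyridine (peracid N-oxidation).

Step 8
Reactants: 13 5-bromo-2,4-dichloropyridine 1-oxide
Product: 14 5-bromo-1,4-dihydroxypyridin-2(1H)-one
Conditions: NaOH (10% aq.), 90 °C; then HCl to pH 2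
Reagents that add atoms: sodium hydroxide, [Na+].[OH-]
Why: The N-oxide activates C2 and C4 (not C5) for SNAr by hydroxide, and the 2-hydroxy N-oxide tautomerises to the N-hydroxy-2-pyridone, so the N–O bond is in place before any alkene exists.

Step 9
Reactants: 14 5-bromo-1,4-dihydroxypyridin-2(1H)-one
Product: 15 5-bromo-1,4-bis(SEMO)pyridin-2(1H)-one
Conditions: Me3SiCH2CH2OCH2Cl (2.4 equiv), iPr2NEt, CH2Cl2, 0 to 23 °C
Reagents that add atoms: 2-(trimethylsilyl)ethoxymethyl chloride, C[Si](C)(C)CCOCCl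
Why: O-Alkylation of the two acidic hydroxyls (N–OH and vinylogous-acid 4-OH) by the hard chloromethyl ether gives fluoride-labile, base-stable SEM ethers.

Step 10
Reactants: 15 5-bromo-1,4-bis(SEMO)pyridin-2(1H)-one; 16 4,4-dimethoxycyclohexa-2,5-dien-1-one
Product: 19 5-(1-hydroxy-4-oxocyclohexa-2,5-dien-1-yl)-1,4-bis(SEMO)pyridin-2(1H)-one, via aryllithium 17 (not isolated), via quinol ketal alkoxide 18 (not isolated)
Conditions: tBuLi (2.05 equiv), THF, −78 °C; then 16, −78 °C; then 10% aq. AcOH, 23 °C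
Reagents that add atoms: water, O
Why: Bromine–lithium exchange (faster than any deprotonation at −78 °C, helped by the ortho SEMO group) followed by 1,2-addition to the quinone monoketal and mild ketal hydrolysis is the classical p-quinol synthesis; no stereocentre is formed.

Step 11
Reactants: 19 p-quinol (name as in step 10)
Product: 20 5-(trans-1,4-dihydroxycyclohexa-2,5-dien-1-yl)-1,4-bis(SEMO)pyridin-2(1H)-one (meso; the two OH groups on opposite ring faces)
Conditions: NaBH4, CeCl3·7H2O, MeOH, −78 °C; neutral work-up, used directly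
Reagents that add atoms: none
Why: Luche 1,2-reduction, with hydride entering from the face of the small tertiary OH, anti to the bulky ortho-alkoxy pyridonyl group (the usual facial preference of 4-oxy-4-substituted cyclohexadienones), so the new OH is trans to the tertiary OH.

Step 12
Reactants: 20 meso trans-dienediol (name as in step 11)
Product: 21 5-[(1R,2S,5R,6R)-2,5-dihydroxy-7-oxabicyclo[4.1.0]hept-3-en-2-yl]-1,4-bis(SEMO)pyridin-2(1H)-one
Conditions: VO(OiPr)3 (2 mol%), (R,R)-N,N′-(cyclohexane-1,2-diyl)bis(N-hydroxy-2,2-diphenylacetamide) (4 mol%), tBuOOH (70% aq., 1.1 equiv), toluene, 0 °C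
Reagents that add atoms: tert-butyl hydroperoxide, CC(C)(C)OO
Why: Proposed new method: vanadium–bishydroxamic acid hydroxyl-directed epoxidation used to desymmetrise a meso 4-aryl-cyclohexa-2,5-diene-1,4-diol; the secondary alkoxide binds the pentavalent vanadium tert-butylperoxo complex and delivers oxygen syn to itself (hence anti to the tertiary OH, which is shielded by the ortho SEMO-pyridone and is a poor substrate class for these catalysts) onto the one enantiotopic cis-alkene that fits the chiral ligand pocket, fixing all four stereocentres (both epoxide carbons and both carbinols) in one C–O bond-forming event, and any minor enantiomer is drained by faster second epoxidation; closest known reactions are the same catalyst's desymmetrisation of acyclic meso divinyl carbinols and vanadium-catalysed syn-epoxidation of cyclohex-2-enols.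

Step 13
Reactants: 21 epoxy-ene-diol (name as in step 12)
Product: 22 5-[(1R,2S,5R,6R)-2,5-dihydroxy-7-oxabicyclo[4.1.0]heptan-2-yl]-1,4-bis(SEMO)pyridin-2(1H)-one
Conditions: 2-nitrobenzenesulfonyl hydrazide (6 equiv), Et3N, CH2Cl2, 23 °C
Reagents that add atoms: none
Why: Diimide reduction transfers H2 concertedly to the remaining cis-alkene and cannot hydrogenolyse the epoxide, the N–O bond or the allylic/benzylic C–O bonds; it is done before the decalin alkene is present.

Step 14
Reactants: 22 epoxydiol (name as in step 13)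
Product: 23 5-[(1R,2S,5R,6R)-2,5-bis(triethylsilyloxy)-7-oxabicyclo[4.1.0]heptan-2-yl]-1,4-bis(SEMO)pyridin-2(1H)-one
Conditions: Et3SiOTf (2.6 equiv), 2,6-lutidine, CH2Cl2, −78 to 0 °C
Reagents that add atoms: triethylsilyl trifluoromethanesulfonate, CC[Si](CC)(CC)OS(=O)(=O)C(F)(F)F
Why: Silyl triflate silylation caps the secondary and the hindered tertiary OH, removing acidic protons and the Payne-rearrangement pathway before the strong-base step.

Step 15
Reactants: 23 bis-TES ether (name as in step 14); 11 (1R,2S,4aR,8aR)-decalin aldehyde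
Product: 25 3-{hydroxy[(1R,2S,4aR,8aR)-2-methyl-1,2,4a,5,6,7,8,8a-octahydronaphthalen-1-yl]methyl}-5-[(1R,2S,5R,6R)-2,5-bis(triethylsilyloxy)-7-oxabicyclo[4.1.0]heptan-2-yl]-1,4-bis(SEMO)pyridin-2(1H)-one (both carbinol epimers), via 3-lithiopyridone 24 (not isolated)
Conditions: LiN(iPr)2 (1.2 equiv), THF, −78 °C; then 11, −78 to −40 °C; AcOH quench
Reagents that add atoms: none
Why: Directed ortho-lithiation at C3, the position flanked by the lactam carbonyl and the 4-SEMO group, followed by 1,2-addition to the aldehyde; the new carbinol centre is removed in the next step.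

Step 16
Reactants: 25 carbinol mixture (name as in step 15)
Product: 26 3-[(1R,2S,4aR,8aR)-2-methyl-1,2,4a,5,6,7,8,8a-octahydronaphthalene-1-carbonyl]-5-[(1R,2S,5R,6R)-2,5-bis(triethylsilyloxy)-7-oxabicyclo[4.1.0]heptan-2-yl]-1,4-bis(SEMO)pyridin-2(1H)-one
Conditions: Dess–Martin periodinane, pyridine, CH2Cl2, 23 °C
Reagents that add atoms: none
Why: Dess–Martin oxidation converts both epimers into one ketone without touching the alkene, epoxide or silyl groups; C1 already has its thermodynamic configuration.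

Step 17
Reactants: 26 protected ketone (name as in step 16)
Product: 27 fischerin
Conditions: Bu4NF (8 equiv), AcOH (4 equiv), THF, 0 to 23 °C
Reagents that add atoms: none
Why: Fluoride cleaves both Si–O bonds and triggers fragmentation of both SEM groups (loss of fluorosilane, ethene and formaldehyde from the good N–O⁻ and vinylogous carboxylate leaving groups), while the AcOH buffer keeps the medium non-basic so the trans tertiary alkoxide cannot start a Payne rearrangement.

## Compound list

1 | 4-chloro-1,1-dimethoxybutane | COC(OC)CCCCl | starting material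
2 | (2E,4E)-hexa-2,4-dien-1-yl acetate | C/C=C/C=C/COC(C)=O | starting material
3 | (4,4-dimethoxybutyl)magnesium chloride | COC(OC)CCC[Mg]Cl | intermediate
4 | (6E,8E)-1,1-dimethoxydeca-6,8-diene | C/C=C/C=C/CCCCC(OC)OC | intermediate
5 | (6E,8E)-deca-6,8-dienal | C/C=C/C=C/CCCCC=O | intermediate
6 | methyl 2-[bis(2,2,2-trifluoroethoxy)phosphoryl]acetate | COC(=O)CP(=O)(OCC(F)(F)F)OCC(F)(F)F | starting material
7 | methyl (2Z,8E,10E)-dodeca-2,8,10-trienoate | C/C=C/C=C/CCCC/C=C\C(=O)OC | intermediate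
8 | (2Z,8E,10E)-dodeca-2,8,10-trien-1-ol | C/C=C/C=C/CCCC/C=C\CO | intermediate
9 | (2Z,8E,10E)-dodeca-2,8,10-trienal | C/C=C/C=C/CCCC/C=C\C=O | intermediate
10 | (1S,2S,4aR,8aR)-2-methyl-1,2,4a,5,6,7,8,8a-octahydronaphthalene-1-carbaldehyde (all-cis endo adduct) | C[C@H]1C=C[C@H]2CCCC[C@H]2[C@H]1C=O | intermediate
11 | (1R,2S,4aR,8aR)-2-methyl-1,2,4a,5,6,7,8,8a-octahydronaphthalene-1-carbaldehyde | C[C@H]1C=C[C@H]2CCCC[C@H]2[C@@H]1C=O | intermediate
12 | 5-bromo-2,4-dichloropyridine | Clc1cc(Cl)c(Br)cn1 | starting material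
13 | 5-bromo-2,4-dichloropyridine 1-oxide | [O-][n+]1cc(Br)c(Cl)cc1Cl | intermediate
14 | 5-bromo-1,4-dihydroxypyridin-2(1H)-one | O=c1cc(O)c(Br)cn1O | intermediate
15 | 5-bromo-1,4-bis{[2-(trimethylsilyl)ethoxy]methoxy}pyridin-2(1H)-one | O=c1cc(OCOCC[Si](C)(C)C)c(Br)cn1OCOCC[Si](C)(C)C | intermediate
16 | 4,4-dimethoxycyclohexa-2,5-dien-1-one | COC1(OC)C=CC(=O)C=C1 | starting material
17 | 5-lithio-1,4-bis(SEMO)pyridin-2(1H)-one | [Li]c1cn(OCOCC[Si](C)(C)C)c(=O)cc1OCOCC[Si](C)(C)C | intermediate
18 | lithium 4,4-dimethoxy-1-[1,4-bis(SEMO)-2-oxo-1,2-dihydropyridin-5-yl]cyclohexa-2,5-dien-1-olate | COC1(OC)C=CC(O[Li])(C=C1)c1cn(OCOCC[Si](C)(C)C)c(=O)cc1OCOCC[Si](C)(C)C | intermediate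
19 | 5-(1-hydroxy-4-oxocyclohexa-2,5-dien-1-yl)-1,4-bis(SEMO)pyridin-2(1H)-one | O=C1C=CC(O)(C=C1)c1cn(OCOCC[Si](C)(C)C)c(=O)cc1OCOCC[Si](C)(C)C | intermediate
20 | 5-(trans-1,4-dihydroxycyclohexa-2,5-dien-1-yl)-1,4-bis(SEMO)pyridin-2(1H)-one (meso) | O=c1cc(OCOCC[Si](C)(C)C)c(cn1OCOCC[Si](C)(C)C)[C@@]1(O)C=C[C@@H](O)C=C1 | intermediate
21 | 5-[(1R,2S,5R,6R)-2,5-dihydroxy-7-oxabicyclo[4.1.0]hept-3-en-2-yl]-1,4-bis(SEMO)pyridin-2(1H)-one | O=c1cc(OCOCC[Si](C)(C)C)c(cn1OCOCC[Si](C)(C)C)[C@@]1(O)C=C[C@@H](O)[C@H]2O[C@H]21 | intermediate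
22 | 5-[(1R,2S,5R,6R)-2,5-dihydroxy-7-oxabicyclo[4.1.0]heptan-2-yl]-1,4-bis(SEMO)pyridin-2(1H)-one | O=c1cc(OCOCC[Si](C)(C)C)c(cn1OCOCC[Si](C)(C)C)[C@@]1(O)CC[C@@H](O)[C@H]2O[C@H]21 | intermediate
23 | 5-[(1R,2S,5R,6R)-2,5-bis(triethylsilyloxy)-7-oxabicyclo[4.1.0]heptan-2-yl]-1,4-bis(SEMO)pyridin-2(1H)-one | O=c1cc(OCOCC[Si](C)(C)C)c(cn1OCOCC[Si](C)(C)C)[C@@]1(O[Si](CC)(CC)CC)CC[C@@H](O[Si](CC)(CC)CC)[C@H]2O[C@H]21 | intermediate
24 | 3-lithio derivative of 23 | [Li]c1c(OCOCC[Si](C)(C)C)c(cn(OCOCC[Si](C)(C)C)c1=O)[C@@]1(O[Si](CC)(CC)CC)CC[C@@H](O[Si](CC)(CC)CC)[C@H]2O[C@H]21 | intermediate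
25 | 3-{hydroxy[(1R,2S,4aR,8aR)-2-methyl-octahydronaphthalen-1-yl]methyl} derivative of 23 (carbinol epimers) | C[C@H]1C=C[C@H]2CCCC[C@H]2[C@@H]1C(O)c1c(OCOCC[Si](C)(C)C)c(cn(OCOCC[Si](C)(C)C)c1=O)[C@@]1(O[Si](CC)(CC)CC)CC[C@@H](O[Si](CC)(CC)CC)[C@H]2O[C@H]21 | intermediate
26 | 3-[(1R,2S,4aR,8aR)-2-methyl-1,2,4a,5,6,7,8,8a-octahydronaphthalene-1-carbonyl]-5-[(1R,2S,5R,6R)-2,5-bis(triethylsilyloxy)-7-oxabicyclo[4.1.0]heptan-2-yl]-1,4-bis(SEMO)pyridin-2(1H)-one | C[C@H]1C=C[C@H]2CCCC[C@H]2[C@@H]1C(=O)c1c(OCOCC[Si](C)(C)C)c(cn(OCOCC[Si](C)(C)C)c1=O)[C@@]1(O[Si](CC)(CC)CC)CC[C@@H](O[Si](CC)(CC)CC)[C@H]2O[C@H]21 | intermediate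
27 | fischerin, 1,4-dihydroxy-5-[(1R,2S,5R,6R)-2,5-dihydroxy-7-oxabicyclo[4.1.0]heptan-2-yl]-3-[(1R,2S,4aR,8aR)-2-methyl-1,2,4a,5,6,7,8,8a-octahydronaphthalene-1-carbonyl]pyridin-2(1H)-one | C[C@H]1C=C[C@H]2CCCC[C@H]2[C@@H]1C(=O)c1c(O)c([C@@]2(O)CC[C@@H](O)[C@H]3O[C@H]32)cn(O)c1=O | target

## Step count and risks

Total steps: 17. Longest linear sequence: 11 (steps 7–17 from 12); the decalin arm is 6 steps before the union.

Steps most likely to fail:

- **Step 12 (new desymmetrising epoxidation).** Risks: direction by the tertiary OH instead of the secondary one, acid-type aromatisation of 20, unknown ee. Fallback with known chemistry, setting out from 20 and returning at 21: achiral hydroxyl-directed epoxidation with VO(acac)2/tBuOOH in toluene at 0 °C (the standard syn-epoxidation of cyclohexenols) gives the racemic epoxy-ene-diol F4, which is separated on a preparative chiral stationary phase to give 21.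
- **Step 6 (new asymmetric IMDA of the Z-enal).** Risks: Z→E isomerisation on the catalyst, insufficient ee. Fallback with known chemistry, setting out from 9 and returning at 11: Me2AlCl (1 equiv), CH2Cl2, −78 °C, the established endo cyclisation of Z-trienals, gives the racemic all-cis aldehyde F1; DBU equilibrates it to the racemic trans,trans aldehyde F2; preparative chiral-phase supercritical-fluid chromatography then delivers 11.
- **Step 10 (aryllithium route to the p-quinol).** Risks: tBuLi attacking the N–O bond or C6 of the pyridone, rearrangement of the electron-rich quinol on acidic unmasking. Fallback setting out from 15 and returning at 19: Suzuki–Miyaura coupling of 15 with 4-hydroxyphenylboronic acid (PdCl2(dppf), K2CO3, dioxane/H2O, 80 °C) gives 5-(4-hydroxyphenyl)-1,4-bis(SEMO)pyridin-2(1H)-one F3; oxidative dearomatisation with PhI(OAc)2 in MeCN/H2O at 0 °C installs the tertiary C–O bond and gives 19.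

## Further compounds

F1 | step 6 | racemic all-cis 2-methyl-1,2,4a,5,6,7,8,8a-octahydronaphthalene-1-carbaldehyde (10 and its enantiomer, 1:1) | C[C@H]1C=C[C@H]2CCCC[C@H]2[C@H]1C=O.C[C@@H]1C=C[C@@H]2CCCC[C@@H]2[C@@H]1C=O
F2 | step 6 | racemic trans,trans aldehyde (11 and its enantiomer, 1:1) | C[C@H]1C=C[C@H]2CCCC[C@H]2[C@@H]1C=O.C[C@@H]1C=C[C@@H]2CCCC[C@@H]2[C@H]1C=O
F3 | step 10 | 5-(4-hydroxyphenyl)-1,4-bis{[2-(trimethylsilyl)ethoxy]methoxy}pyridin-2(1H)-one | O=c1cc(OCOCC[Si](C)(C)C)c(cn1OCOCC[Si](C)(C)C)-c1ccc(O)cc1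
F4 | step 12 | racemic epoxy-ene-diol (21 and its enantiomer, 1:1) | O=c1cc(OCOCC[Si](C)(C)C)c(cn1OCOCC[Si](C)(C)C)[C@@]1(O)C=C[C@@H](O)[C@H]2O[C@H]21.O=c1cc(OCOCC[Si](C)(C)C)c(cn1OCOCC[Si](C)(C)C)[C@]1(O)C=C[C@H](O)[C@@H]2O[C@@H]21
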